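**Retrosynthetic overview**
1. The target comes from its tetra-O-methyl ether by BBr3 cleavage in the last step. The CHO group is carried as CO2Et, then CH2OH, through all C–C bond formations.
2. The C3–aryl bond comes from Suzuki coupling of a 3-bromobenzofuran with 3,5-dimethoxyphenylboronic acid. The bromide comes from C3-selective NBS bromination of the 4-acetoxy-2-arylbenzofuran.
3. Ring A (the benzene ring) comes from Ac2O/NaOAc ring closure (C3a–C4 bond) of a furylidene-succinic half-ester. This fixes the 4-O/6-CO2Et pattern with no regiochemical choice.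
4. The key disconnection is C6–C7: a Stobbe condensation (intermolecular aldol addition, lactonisation, elimination) of 5-(4-methoxyphenyl)furfural with diethyl succinate.
5. Ring order: the furan ring is bought (5-bromofurfural, arylated at C5) and ring A is then built onto it. Both outer aryl rings are introduced intact.

Assumption: the target has no stereocentre, no stereogenic axis (both aryl groups are symmetric about their bond axes) and no C=C stereo-unit, so it is achiral and there is no enantiomer to select; the only stereo-element in the route is the E-alkene of 6 and 7.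

**Step 1**
Reactants: 1 5-bromofuran-2-carbaldehyde; 2 (4-methoxyphenyl)boronic acid
Product: 3 5-(4-methoxyphenyl)furan-2-carbaldehyde
Conditions: Pd(PPh3)4 (3 mol %), Na2CO3 (2 equiv), DME/H2O 3:1, 80 °C, 6 h
Reagents that add atoms: none
Why: Suzuki–Miyaura coupling, in which the C5–Br bond of the electron-poor furfural adds readily to zerovalent palladium and the aldehyde is inert to aqueous carbonate, so the furan–aryl bond forms cleanly and no stereocentre is created.

**Step 2**
Reactants: 3 5-(4-methoxyphenyl)furan-2-carbaldehyde; 4 diethyl succinate (1.5 equiv)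
Product: 6 (E)-3-(ethoxycarbonyl)-4-[5-(4-methoxyphenyl)furan-2-yl]but-3-enoic acid, via paraconate lactone 5 (not isolated)
Conditions: KOtBu (1.3 equiv), t-BuOH, reflux, 3 h; then 2 M HCl; acid–base extraction
Reagents that add atoms: none
Why: Stobbe condensation, in which the succinate enolate adds to the non-enolisable aldehyde in an intermolecular aldol addition (future C6–C7 bond), the alkoxide lactonises to racemic 5, and irreversible E1cB opening to the carboxylate drives the sequence, destroys both transient stereocentres and gives mainly the E-alkene (furyl trans to CO2Et, cis to CH2CO2H), which is the geometry needed for ring closure.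

**Step 3**
Reactants: 6 (E)-3-(ethoxycarbonyl)-4-[5-(4-methoxyphenyl)furan-2-yl]but-3-enoic acid
Product: 9 ethyl 4-acetoxy-2-(4-methoxyphenyl)-1-benzofuran-6-carboxylate, via mixed anhydride 7 (not isolated), via free phenol 8 (not isolated)
Conditions: Ac2O (solvent), NaOAc (1.5 equiv), reflux (140 °C), 3 h
Reagents that add atoms: acetic anhydride CC(=O)OC(C)=O
Why: Stobbe-type benzannulation, an intramolecular Friedel–Crafts acylation of furan C3 (the only position the cis CH2CO chain can reach) by mixed anhydride 7, followed by enolisation to phenol 8 and in situ acetylation, so ring A forms with its 4-oxygen and 6-ester in fixed positions.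

**Step 4**
Reactants: 9 ethyl 4-acetoxy-2-(4-methoxyphenyl)-1-benzofuran-6-carboxylate
Product: 10 ethyl 4-acetoxy-3-bromo-2-(4-methoxyphenyl)-1-benzofuran-6-carboxylate
Conditions: NBS (1.05 equiv), MeCN, 0 °C → rt, dark
Reagents that add atoms: N-bromosuccinimide O=C1CCC(=O)N1Br
Why: Electrophilic aromatic bromination, in which C3 is the enol-ether-like β-carbon of the furan ring and is further activated by the 2-anisyl group, whereas ring A carries an ester and only a weakly donating acetate (the reason for brominating before the acetate is exchanged for methyl), so one equivalent of NBS reacts at C3.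

**Step 5**
Reactants: 10 ethyl 4-acetoxy-3-bromo-2-(4-methoxyphenyl)-1-benzofuran-6-carboxylate
Product: 11 ethyl 3-bromo-4-hydroxy-2-(4-methoxyphenyl)-1-benzofuran-6-carboxylate
Conditions: K2CO3 (1.5 equiv), EtOH, 50 °C, 2 h; then 1 M HCl
Reagents that add atoms: none
Why: Base-mediated transesterification (ethanolysis) of the activated aryl acetate is much faster than attack on the benzoate, and ethanol as solvent makes any exchange at the ethyl ester degenerate, while the aryl bromide is untouched.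

**Step 6**
Reactants: 11 ethyl 3-bromo-4-hydroxy-2-(4-methoxyphenyl)-1-benzofuran-6-carboxylate
Product: 12 ethyl 3-bromo-4-methoxy-2-(4-methoxyphenyl)-1-benzofuran-6-carboxylate
Conditions: MeI (2 equiv), K2CO3 (2 equiv), DMF, rt, 6 h
Reagents that add atoms: iodomethane CI
Why: Williamson ether synthesis (SN2 methylation of the only phenoxide present) protects the 4-OH against the later hydride and MnO2 steps with the same group as the other three phenols, so one final operation frees all four.

**Step 7**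
Reactants: 12 ethyl 3-bromo-4-methoxy-2-(4-methoxyphenyl)-1-benzofuran-6-carboxylate; 13 (3,5-dimethoxyphenyl)boronic acid (1.5 equiv)
Product: 14 ethyl 3-(3,5-dimethoxyphenyl)-4-methoxy-2-(4-methoxyphenyl)-1-benzofuran-6-carboxylate
Conditions: Pd(OAc)2 (5 mol %), SPhos (10 mol %), K3PO4 (3 equiv), toluene/H2O 10:1, 100 °C, 12 h
Reagents that add atoms: none
Why: Suzuki–Miyaura coupling, in which the bulky electron-rich biarylphosphine gives a monoligated zerovalent palladium species that inserts into the flanked C3–Br bond and speeds reductive elimination, the boronic acid has no ortho substituent and resists protodeboronation, and the ethyl ester tolerates phosphate base.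

**Step 8**
Reactants: 14 ethyl 3-(3,5-dimethoxyphenyl)-4-methoxy-2-(4-methoxyphenyl)-1-benzofuran-6-carboxylate
Product: 15 [3-(3,5-dimethoxyphenyl)-4-methoxy-2-(4-methoxyphenyl)-1-benzofuran-6-yl]methanol
Conditions: LiAlH4 (1.2 equiv), THF, 0 °C → rt, 1 h; Na2SO4·10H2O quench
Reagents that add atoms: none
Why: Hydride reduction of the ester, the only reducible group present (aryl methyl ethers and the benzofuran are inert), goes fully to the primary alcohol and avoids the over-reduction problem of a direct ester-to-aldehyde reduction.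

**Step 9**
Reactants: 15 [3-(3,5-dimethoxyphenyl)-4-methoxy-2-(4-methoxyphenyl)-1-benzofuran-6-yl]methanol
Product: 16 3-(3,5-dimethoxyphenyl)-4-methoxy-2-(4-methoxyphenyl)-1-benzofuran-6-carbaldehyde
Conditions: activated MnO2 (15 equiv), CH2Cl2, rt, 12 h; filter through Celite
Reagents that add atoms: none
Why: Heterogeneous MnO2 oxidation is selective for benzylic alcohols, stops at the aldehyde and does not touch the fully O-methylated electron-rich rings.

**Step 10**
Reactants: 16 3-(3,5-dimethoxyphenyl)-4-methoxy-2-(4-methoxyphenyl)-1-benzofuran-6-carbaldehyde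
Product: 18 3-(3,5-dihydroxyphenyl)-4-hydroxy-2-(4-hydroxyphenyl)-1-benzofuran-6-carbaldehyde, via tetrakis(dibromoboryl) ether 17 (not isolated)
Conditions: BBr3 (8 equiv, 1 M in CH2Cl2), CH2Cl2, −78 °C → rt, 12 h; then ice/H2O, 1 h; EtOAc extraction
Reagents that add atoms: none
Why: Lewis-acid aryl methyl ether cleavage (BBr3 coordinates each ether oxygen and bromide removes the methyl group by SN2), with excess reagent to cover reversible complexation of the aromatic aldehyde, and the aqueous quench hydrolyses borate 17 and frees the carbonyl to give the achiral target 18.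

**Compound list**
1 | 5-bromofuran-2-carbaldehyde | O=Cc1ccc(Br)o1 | starting material
2 | (4-methoxyphenyl)boronic acid | COc1ccc(B(O)O)cc1 | starting material
3 | 5-(4-methoxyphenyl)furan-2-carbaldehyde | COc1ccc(-c2ccc(C=O)o2)cc1 | intermediate
4 | diethyl succinate | CCOC(=O)CCC(=O)OCC | starting material
5 | ethyl 2-[5-(4-methoxyphenyl)furan-2-yl]-5-oxooxolane-3-carboxylate (racemic cis/trans mixture) | CCOC(=O)C1CC(=O)OC1c1ccc(-c2ccc(OC)cc2)o1 | intermediate (not isolated)
6 | (E)-3-(ethoxycarbonyl)-4-[5-(4-methoxyphenyl)furan-2-yl]but-3-enoic acid | CCOC(=O)/C(CC(=O)O)=C/c1ccc(-c2ccc(OC)cc2)o1 | intermediate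
7 | acetic (E)-3-(ethoxycarbonyl)-4-[5-(4-methoxyphenyl)furan-2-yl]but-3-enoic anhydride | CCOC(=O)/C(CC(=O)OC(C)=O)=C/c1ccc(-c2ccc(OC)cc2)o1 | intermediate (not isolated)
8 | ethyl 4-hydroxy-2-(4-methoxyphenyl)-1-benzofuran-6-carboxylate | CCOC(=O)c1cc(O)c2cc(-c3ccc(OC)cc3)oc2c1 | intermediate (not isolated)
9 | ethyl 4-acetoxy-2-(4-methoxyphenyl)-1-benzofuran-6-carboxylate | CCOC(=O)c1cc(OC(C)=O)c2cc(-c3ccc(OC)cc3)oc2c1 | intermediate
10 | ethyl 4-acetoxy-3-bromo-2-(4-methoxyphenyl)-1-benzofuran-6-carboxylate | CCOC(=O)c1cc(OC(C)=O)c2c(Br)c(-c3ccc(OC)cc3)oc2c1 | intermediate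
11 | ethyl 3-bromo-4-hydroxy-2-(4-methoxyphenyl)-1-benzofuran-6-carboxylate | CCOC(=O)c1cc(O)c2c(Br)c(-c3ccc(OC)cc3)oc2c1 | intermediate
12 | ethyl 3-bromo-4-methoxy-2-(4-methoxyphenyl)-1-benzofuran-6-carboxylate | CCOC(=O)c1cc(OC)c2c(Br)c(-c3ccc(OC)cc3)oc2c1 | intermediate
13 | (3,5-dimethoxyphenyl)boronic acid | COc1cc(OC)cc(B(O)O)c1 | starting material
14 | ethyl 3-(3,5-dimethoxyphenyl)-4-methoxy-2-(4-methoxyphenyl)-1-benzofuran-6-carboxylate | CCOC(=O)c1cc(OC)c2c(-c3cc(OC)cc(OC)c3)c(-c3ccc(OC)cc3)oc2c1 | intermediate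
15 | [3-(3,5-dimethoxyphenyl)-4-methoxy-2-(4-methoxyphenyl)-1-benzofuran-6-yl]methanol | OCc1cc(OC)c2c(-c3cc(OC)cc(OC)c3)c(-c3ccc(OC)cc3)oc2c1 | intermediate
16 | 3-(3,5-dimethoxyphenyl)-4-methoxy-2-(4-methoxyphenyl)-1-benzofuran-6-carbaldehyde | O=Cc1cc(OC)c2c(-c3cc(OC)cc(OC)c3)c(-c3ccc(OC)cc3)oc2c1 | intermediate
17 | 3-[3,5-bis(dibromoboryloxy)phenyl]-4-(dibromoboryloxy)-2-[4-(dibromoboryloxy)phenyl]-1-benzofuran-6-carbaldehyde (idealised borate) | O=Cc1cc(OB(Br)Br)c2c(-c3cc(OB(Br)Br)cc(OB(Br)Br)c3)c(-c3ccc(OB(Br)Br)cc3)oc2c1 | intermediate (not isolated)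
18 | 3-(3,5-dihydroxyphenyl)-4-hydroxy-2-(4-hydroxyphenyl)-1-benzofuran-6-carbaldehyde (achiral) | O=Cc1cc(O)c2c(-c3cc(O)cc(O)c3)c(-c3ccc(O)cc3)oc2c1 | target

**Total step count:** 10
**Longest linear sequence:** 10 steps (1 → 18); 2, 4 and 13 enter as bought building blocks.

**Three steps most likely to fail**

Risk 1 (step 3, benzannulation of 6): the electron-rich 5-anisylfuran may resinify in refluxing Ac2O, or the minor Z half-ester may lower the yield. The fallback builds ring A before the anisyl group is attached. It sets out from 4 and comes back to the route at 9.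
- Stobbe condensation of 4 with bought furfural (KOtBu, t-BuOH, reflux) gives (E)-3-(ethoxycarbonyl)-4-(furan-2-yl)but-3-enoic acid F1.
- Ac2O/NaOAc closure of this unsubstituted, well-behaved substrate gives ethyl 4-acetoxy-1-benzofuran-6-carboxylate F2.
- C2-selective C–H borylation ([Ir(OMe)(cod)]2, 4,4'-di-tert-butyl-2,2'-bipyridine, B2pin2, THF, 60 °C) gives ethyl 4-acetoxy-2-(4,4,5,5-tetramethyl-1,3,2-dioxaborolan-2-yl)-1-benzofuran-6-carboxylate F3.
- Suzuki coupling of F3 with 4-bromoanisole (PdCl2(dppf), anhydrous K3PO4, dioxane, 80 °C) delivers 9. If part of the acetate is lost, brief Ac2O/pyridine treatment of the crude converts the resulting 8 back into 9.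

Risk 2 (step 7, Suzuki coupling at the flanked C3 position of 12): hydrodebromination or a stalled coupling is possible between the 2-aryl and the peri 4-OMe group. The fallback installs the 3,5-dimethoxyphenyl ring on the furan, where that position is unhindered, and only then builds ring A by the same Stobbe sequence. It sets out from 1 and comes back at 14.
- Bromination of 1 (Br2, AlCl3, CH2Cl2, 0 °C → rt) gives 4,5-dibromofuran-2-carbaldehyde F4.
- The more electrophilic C5–Br couples first with 2 (1.0 equiv, Pd(PPh3)4, Na2CO3, DME/H2O, 70 °C) to give 4-bromo-5-(4-methoxyphenyl)furan-2-carbaldehyde F5.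
- A second Suzuki coupling with 13 gives 4-(3,5-dimethoxyphenyl)-5-(4-methoxyphenyl)furan-2-carbaldehyde F6.
- Stobbe condensation of F6 with 4 (KOtBu, t-BuOH) gives (E)-4-[4-(3,5-dimethoxyphenyl)-5-(4-methoxyphenyl)furan-2-yl]-3-(ethoxycarbonyl)but-3-enoic acid F7.
- Ac2O/NaOAc at reflux gives ethyl 4-acetoxy-3-(3,5-dimethoxyphenyl)-2-(4-methoxyphenyl)-1-benzofuran-6-carboxylate F8.
- K2CO3/EtOH gives ethyl 3-(3,5-dimethoxyphenyl)-4-hydroxy-2-(4-methoxyphenyl)-1-benzofuran-6-carboxylate F9, and MeI/K2CO3 in DMF gives 14.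

Risk 3 (step 10, fourfold demethylation in the presence of the aldehyde): incomplete cleavage, benzal bromide formation or condensation of the free aldehyde with the liberated resorcinol ring under strong Lewis acid could erode the yield. The fallback removes the methyl groups before the aldehyde exists and carries the phenols as fluoride-labile silyl ethers. It sets out from 14 and comes back at 18.
- BBr3 (CH2Cl2, −78 → 0 °C) on 14 gives ethyl 3-(3,5-dihydroxyphenyl)-4-hydroxy-2-(4-hydroxyphenyl)-1-benzofuran-6-carboxylate F10. Any free acid formed is re-esterified with EtOH and catalytic H2SO4.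
- TBSCl/imidazole (DMF, 40 °C) gives ethyl 4-(tert-butyldimethylsilyloxy)-3-[3,5-bis(tert-butyldimethylsilyloxy)phenyl]-2-[4-(tert-butyldimethylsilyloxy)phenyl]-1-benzofuran-6-carboxylate F11.
- i-Bu2AlH (CH2Cl2, −78 °C) gives the corresponding tetrasilylated benzofuran-6-ylmethanol F12.
- MnO2 (CH2Cl2, rt) gives the tetrasilylated benzofuran-6-carbaldehyde F13.
- Bu4NF buffered with AcOH (THF, 0 °C) releases 18 under nearly neutral conditions.

**Further compounds**
F1 | step 3 | (E)-3-(ethoxycarbonyl)-4-(furan-2-yl)but-3-enoic acid | CCOC(=O)/C(CC(=O)O)=C/c1ccco1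
F2 | step 3 | ethyl 4-acetoxy-1-benzofuran-6-carboxylate | CCOC(=O)c1cc(OC(C)=O)c2ccoc2c1
F3 | step 3 | ethyl 4-acetoxy-2-(4,4,5,5-tetramethyl-1,3,2-dioxaborolan-2-yl)-1-benzofuran-6-carboxylate | CCOC(=O)c1cc(OC(C)=O)c2cc(B3OC(C)(C)C(C)(C)O3)oc2c1
F4 | step 7 | 4,5-dibromofuran-2-carbaldehyde | O=Cc1cc(Br)c(Br)o1
F5 | step 7 | 4-bromo-5-(4-methoxyphenyl)furan-2-carbaldehyde | O=Cc1cc(Br)c(-c2ccc(OC)cc2)o1
F6 | step 7 | 4-(3,5-dimethoxyphenyl)-5-(4-methoxyphenyl)furan-2-carbaldehyde | O=Cc1cc(-c2cc(OC)cc(OC)c2)c(-c2ccc(OC)cc2)o1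
F7 | step 7 | (E)-4-[4-(3,5-dimethoxyphenyl)-5-(4-methoxyphenyl)furan-2-yl]-3-(ethoxycarbonyl)but-3-enoic acid | CCOC(=O)/C(CC(=O)O)=C/c1cc(-c2cc(OC)cc(OC)c2)c(-c2ccc(OC)cc2)o1
F8 | step 7 | ethyl 4-acetoxy-3-(3,5-dimethoxyphenyl)-2-(4-methoxyphenyl)-1-benzofuran-6-carboxylate | CCOC(=O)c1cc(OC(C)=O)c2c(-c3cc(OC)cc(OC)c3)c(-c3ccc(OC)cc3)oc2c1
F9 | step 7 | ethyl 3-(3,5-dimethoxyphenyl)-4-hydroxy-2-(4-methoxyphenyl)-1-benzofuran-6-carboxylate | CCOC(=O)c1cc(O)c2c(-c3cc(OC)cc(OC)c3)c(-c3ccc(OC)cc3)oc2c1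
F10 | step 10 | ethyl 3-(3,5-dihydroxyphenyl)-4-hydroxy-2-(4-hydroxyphenyl)-1-benzofuran-6-carboxylate | CCOC(=O)c1cc(O)c2c(-c3cc(O)cc(O)c3)c(-c3ccc(O)cc3)oc2c1
F11 | step 10 | ethyl 4-(tert-butyldimethylsilyloxy)-3-[3,5-bis(tert-butyldimethylsilyloxy)phenyl]-2-[4-(tert-butyldimethylsilyloxy)phenyl]-1-benzofuran-6-carboxylate | CCOC(=O)c1cc(O[Si](C)(C)C(C)(C)C)c2c(-c3cc(O[Si](C)(C)C(C)(C)C)cc(O[Si](C)(C)C(C)(C)C)c3)c(-c3ccc(O[Si](C)(C)C(C)(C)C)cc3)oc2c1
F12 | step 10 | {4-(tert-butyldimethylsilyloxy)-3-[3,5-bis(tert-butyldimethylsilyloxy)phenyl]-2-[4-(tert-butyldimethylsilyloxy)phenyl]-1-benzofuran-6-yl}methanol | OCc1cc(O[Si](C)(C)C(C)(C)C)c2c(-c3cc(O[Si](C)(C)C(C)(C)C)cc(O[Si](C)(C)C(C)(C)C)c3)c(-c3ccc(O[Si](C)(C)C(C)(C)C)cc3)oc2c1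
F13 | step 10 | 4-(tert-butyldimethylsilyloxy)-3-[3,5-bis(tert-butyldimethylsilyloxy)phenyl]-2-[4-(tert-butyldimethylsilyloxy)phenyl]-1-benzofuran-6-carbaldehyde | O=Cc1cc(O[Si](C)(C)C(C)(C)C)c2c(-c3cc(O[Si](C)(C)C(C)(C)C)cc(O[Si](C)(C)C(C)(C)C)c3)c(-c3ccc(O[Si](C)(C)C(C)(C)C)cc3)oc2c1
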